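The earlier runs and the new flask were computed with made-up constants.

Take a stirred vessel in which the second reagent stands from the first minute and condenses with itself, whether or not any intermediate is there to meet it.

| setting | east | north-west | spring | summer | winter | midnight |
|---|---|---|---|---|---|---|
| substrate | 0.32 M | 0.32 M | 0.32 M | 0.32 M | 0.32 M (fed, over 20 h) | 0.32 M |
| partner | 1 equiv | 2 equiv | 1.00 equiv (fed, over 20 h) | 1.00 equiv (fed, over 20 h) | 1.00 equiv | 1.00 equiv |
| second reagent | 4 equiv | 4 equiv | 4.00 equiv | 4.00 equiv | 4.00 equiv | 4.00 equiv |
| temperature | 20 °C | 20 °C | 20 °C |  | 20 °C | 20 °C |
| remark | run made earlier | run made earlier | all else is in the flask from the start; the feed brings no volume worth counting | the addition at −20 °C, then warmed to 20 °C; the feed brings no volume worth counting | all else is in the flask from the start; the feed brings no volume worth counting | everything together at the start |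
| time |  |  | 50 h | 50 h | 50 h | 50 h |

| run | time / h | target / % | substrate / % |
|---|---|---|---|
| east | 8.00 | 17.2 | 36.9 |
| east | 15.0 | 26.4 | 23.8 |
| east | 25.0 | 34.9 | 15.6 |
| east | 30.0 | 37.8 | 13.4 |
| east | 40.0 | 42.0 | 9.4 |
| east | 48.0 | 43.6 | 8.3 |
| north-west | 0.833 | 2.1 | 71.3 |
| north-west | 1.33 | 3.5 | 60.0 |
| north-west | 2.00 | 5.6 | 48.4 |
| north-west | 4.00 | 13.7 | 26.3 |
| north-west | 6.00 | 20.3 | 15.0 |
| north-west | 10.0 | 30.2 | 5.6 |

(scatter of a reading: 0.5 percentage points)

- the flask with the highest amount of target, in percent of the substrate charged ("all alike" if they lie within 1.5 percentage points) (spring / summer / winter / midnight / all alike)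
- final target, as a percentage of the substrate charged, in spring
- final target, as a percentage of the substrate charged, in summer
- final target, as a percentage of the substrate charged, in winter
- final target, as a percentage of the substrate charged, in midnight

First close the balance of substrate: the intermediate is what substrate and target leave of the charge. Call κ the pseudo-first-order capture constant, the target gained per hour per intermediate standing, and τ its reciprocal, the waiting time.

The north-west run between 2.00 h and 4.00 h reads κ = 0.0764 /h. The east run between 15.0 h and 30.0 h reads a weaker 0.0154 /h.

Draw τ = b + a·t through both windows, with the ageing number a = 2.66, the hours of waiting added per hour, and b = 5.12 h.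

Integrate κ from birth to the end. The share captured, c, is one minus the ratio of τ at birth to τ at the end, raised to the power of one over a.

Take the first east reading as a typical birth: c = 46.4%. Feeding delays births by about half the feed, 10.0 h, so c = 30.3%, a ratio r of 0.653.

Now test what must be known well. Doubling b gives r = 0.663. Doubling a gives 0.609. Doubling the delay gives 0.404. So the delay moves r further than either constant.

Midnight repeats east: extend its last reading to 44.3%. Spring is then 28.9%, and winter the same, with substrate and partner reacting one for one. Summer, if the cold holds it still (a guess), is east at 30.0 h: 37.8%. Midnight ranks above both.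

The forecast names midnight, with 29% for spring, 38% for summer, 29% for winter and 44.5% for midnight, close to this reckoning but not equal to it, and its grounds for spring and winter are that the “intermediate forms late, after the reagent has decayed”.

The flasks give 29.2% in spring, 37.8% in summer, 29.2% in winter and 44.9% in midnight, so midnight leads. Spring at 50.0 h holds intermediate 59.8% beside second reagent 3.29% of its charge. With the ageing number, τ there is 138 h, longer than the whole run.

    substrate + partner → intermediate (k = 0.675 /M/h, Ea = 75.0 kJ/mol)
    second reagent + intermediate → target (k = 0.118 /M/h, Ea = 85.0 kJ/mol)
    2 second reagent → self-condensation product (k = 0.127 /M/h, Ea = 80.0 kJ/mol)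
    (constants at 20 °C)

A neighbouring flask is spring charged with 1.60 equiv of second reagent. Hold a and stretch b by the charge ratio to 12.8 h: c = 28.1%, which scales spring to 27.1%. The flask gives 24.9%.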